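The 2-oxo-2H-pyran-6-carboxylic acid unit (ring O1, C2–C6, plus the carboxyl carbon on C6) contains six carbons laid out as a lactonised 2-hydroxymuconic acid. It is therefore read as a benzene ring cut between two neighbouring C–OH carbons, and the whole plan rests on that disconnection. In one operation a peracid cleaves arene C4–C5 of a 3,4,5-trihydroxybenzyl group, and the oxygen on arene C3 is acylated by the new C5 carboxyl, closing pyranone O1–C2. The precursor is the trans-(3R,4R)-dibenzylbutyrolactone with the veratryl group at C4 and the free pyrogallol at C3. It is made by Stobbe condensation, asymmetric hydrogenation, trans-selective enolate benzylation and hydrogenolysis.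

Key step: step 8

Remarks before the route (arene numbering: C1 carries the CH2 group)
- Stereochemistry: both lactone centres of the target are R and the two arms are trans. The C4 descriptor stays R from the hydrogenated half-ester to the target, because the priority order at that carbon does not change.
- Geometry: the oxygen on arene C3 is exocyclic. After the cut it lies trans to C1 across C2=C3 and cannot reach C5; only the C1=C6 alkene inherits a useful Z geometry. Ring closure therefore needs an enol–keto–enol inversion. For this reason the C3 oxygen is kept as a free hydroxyl (an enol ether would be locked), and an aqueous acid stage belongs to the key step.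
- Route design: C3 is set by direct enolate benzylation. A benzylidene/hydrogenation sequence would add hydrogen anti to the C4 arm and give the cis lactone. The base equilibration then needed is not compatible with a pyrogallol.
- Assumption: the (S,S)-bisphospholane catalyst is taken to give the (R)-half-ester, as is usual for itaconates. The sense is checked at the veratryl lactone against its known (R)-enantiomer, and the mirror-image catalyst is used if needed.

Step 1
Reactants: 1 3,4-dimethoxybenzaldehyde; 2 dimethyl succinate
Product: 3 (E)-4-(3,4-dimethoxyphenyl)-3-(methoxycarbonyl)but-3-enoic acid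
Conditions: NaOMe (1.5 equiv), MeOH, reflux; then aq. HCl
Reagents that add atoms: none
Why: Stobbe condensation, in which the succinate enolate adds to the non-enolisable aldehyde and the sequence ends irreversibly in a carboxylate; aromatic aldehydes give mainly the E half-ester (aryl trans to the ester), which can be crystallised.

Step 2
Reactants: 3 (E)-4-(3,4-dimethoxyphenyl)-3-(methoxycarbonyl)but-3-enoic acid
Product: 4 (R)-4-(3,4-dimethoxyphenyl)-3-(methoxycarbonyl)butanoic acid
Conditions: H2 (5 bar), [Rh(cod)((S,S)-Et-DuPHOS)]BF4 (0.2 mol%), NaOMe (10 mol%), MeOH, rt; crystallisation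
Reagents that add atoms: none
Why: Rhodium-catalysed asymmetric hydrogenation of a Stobbe-type itaconate half-ester, in which the carboxylate arm chelates rhodium beside the alkene so that the C2-symmetric ligand fixes the face that receives H2 and sets the R centre that becomes lactone C4.

Step 3
Reactants: 4 (R)-4-(3,4-dimethoxyphenyl)-3-(methoxycarbonyl)butanoic acid
Product: 7 (R)-4-(3,4-dimethoxybenzyl)dihydrofuran-2(3H)-one, via potassium carboxylate 5 (not isolated), via hydroxy acid 6 (not isolated)
Conditions: KOH (1.0 equiv), EtOH; Ca(BH4)2 (from CaCl2 + NaBH4), EtOH, −10 °C to rt; then 2 M HCl, rt to 40 °C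
Reagents that add atoms: none
Why: Chemoselective borohydride reduction, in which the carboxylate anion is inert while the methyl ester goes to the primary alcohol, followed by acid lactonisation (5-exo-trig); only one equivalent of base is used, so the centre alpha to the ester is not racemised, and after reduction it can no longer epimerise.

Step 4
Reactants: 8 3,4,5-tris(benzyloxy)benzaldehyde
Product: 9 [3,4,5-tris(benzyloxy)phenyl]methanol
Conditions: NaBH4, THF–MeOH, 0 °C
Reagents that add atoms: none
Why: Borohydride reduction of an aromatic aldehyde to the benzylic alcohol, to which benzyl ethers are inert.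

Step 5
Reactants: 9 [3,4,5-tris(benzyloxy)phenyl]methanol
Product: 10 3,4,5-tris(benzyloxy)benzyl bromide
Conditions: PBr3 (0.4 equiv), CH2Cl2, 0 °C; used fresh
Reagents that add atoms: phosphorus tribromide BrP(Br)Br
Why: Bromination of a primary benzylic alcohol through its phosphite ester (SN2 by bromide), run cold and briefly so that the benzyl ethers survive.

Step 6
Reactants: 7 (R)-4-(3,4-dimethoxybenzyl)dihydrofuran-2(3H)-one; 10 3,4,5-tris(benzyloxy)benzyl bromide
Product: 12 (3R,4R)-3-[3,4,5-tris(benzyloxy)benzyl]-4-(3,4-dimethoxybenzyl)dihydrofuran-2(3H)-one, via lithium enolate 11 (not isolated)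
Conditions: LiHMDS (1.05 equiv), THF, −78 °C; then 10, −78 to −30 °C
Reagents that add atoms: none
Why: Enolate alkylation (SN2) of a beta-substituted gamma-butyrolactone, in which the bromide meets the planar enolate 11 on the face opposite the C4 veratryl arm and sets C3 as R (trans), the standard outcome for dibenzylbutyrolactone lignans.

Step 7
Reactants: 12 (3R,4R)-3-[3,4,5-tris(benzyloxy)benzyl]-4-(3,4-dimethoxybenzyl)dihydrofuran-2(3H)-one
Product: 13 (3R,4R)-4-(3,4-dimethoxybenzyl)-3-(3,4,5-trihydroxybenzyl)dihydrofuran-2(3H)-one
Conditions: H2 (1 atm), 10% Pd/C, degassed EtOAc–EtOH, rt; filtered and concentrated under Ar, used at once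
Reagents that add atoms: none
Why: Catalytic hydrogenolysis of benzyl aryl ethers under neutral conditions, which leaves the methyl ethers, the lactone and both stereocentres untouched and gives only a volatile co-product, so the air-sensitive triol needs no chromatography.

Step 8
Reactants: 13 (3R,4R)-4-(3,4-dimethoxybenzyl)-3-(3,4,5-trihydroxybenzyl)dihydrofuran-2(3H)-one
Product: 19 4-{[(3R,4R)-4-(3,4-dimethoxybenzyl)-2-oxotetrahydrofuran-3-yl]methyl}-2-oxo-2H-pyran-6-carboxylic acid, via hydroxy-ortho-quinone 14 (not isolated), via muconic anhydride 15 (not isolated), via (2E,4Z)-enol diacid 16 (not isolated), via keto diacid 17 (not isolated), via (2Z,4Z)-enol diacid 18 (not isolated)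
Conditions: AcOOH (2.1 equiv, about 35% in AcOH), Fe(acac)3 (2 mol%), NaOAc (5 mol%), EtOAc, 0 °C, 13 added slowly under Ar (final ≤ 0.01 M); Me2S until peroxide-free; then THF–1 M aq. HCl, 40 °C; crystallisation
Reagents that add atoms: peracetic acid CC(=O)OO; water O (enters when the anhydride opens, an equal amount leaves on ring closure)
Why: Iron(III) chelates the vicinal hydroxyls and the peracid dehydrogenates the triol to quinone 14, a second peracid molecule adds to a quinone carbonyl and a Baeyer-Villiger-type acyl shift inserts oxygen into arene C4-C5 to give the seven-membered anhydride 15, which is the established course of the peracid (intradiol) cleavage of catechols and pyrogallols to muconic acids. Water opens 15 to diacid 16, in which only the arene C1=C6 alkene has inherited a useful geometry (Z, C5 held next to C2), whereas the oxygen on C3, exocyclic in the arene, lies trans to C1 and points away from C5. Aqueous acid therefore ketonises 16 to 17, rotation about C2-C3 and re-enolisation give 18, and its enol oxygen attacks the C5 carboxyl in a 6-exo-trig addition-elimination that expels water and forms pyranone O1-C2, the conjugated pyranone being the one species that leaves this equilibrium. No stereocentre is formed, and lactone C3 and C4 are not at risk because the medium is never basic and the trans arrangement is the more stable one in any case. The step needs chemoselectivity for the triol over the veratryl ring, secured by its far lower oxidation potential, its chelation to iron and the fact that a bis(methyl ether) cannot become a quinone; it needs acyl rather than alkenyl migration in the perester adduct, which is the normal preference of alpha-dicarbonyl compounds; the choice between the C3-C4 and C4-C5 cuts is immaterial because both give 19. Slow addition at high dilution keeps 14 away from unreacted 13, and reducing the residual peracid before the acid stage protects the alpha-keto acid 17 from oxidative decarboxylation.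

Compound list
1 | 3,4-dimethoxybenzaldehyde | COc1ccc(C=O)cc1OC | starting material
2 | dimethyl succinate | COC(=O)CCC(=O)OC | starting material
3 | (E)-4-(3,4-dimethoxyphenyl)-3-(methoxycarbonyl)but-3-enoic acid | COC(=O)/C(CC(=O)O)=C/c1ccc(OC)c(OC)c1 | intermediate
4 | (R)-4-(3,4-dimethoxyphenyl)-3-(methoxycarbonyl)butanoic acid | COC(=O)[C@@H](CC(=O)O)Cc1ccc(OC)c(OC)c1 | intermediate
5 | potassium (R)-4-(3,4-dimethoxyphenyl)-3-(methoxycarbonyl)butanoate | COC(=O)[C@@H](CC(=O)[O-])Cc1ccc(OC)c(OC)c1.[K+] | intermediate (not isolated)
6 | (R)-4-(3,4-dimethoxyphenyl)-3-(hydroxymethyl)butanoic acid | OC[C@@H](CC(=O)O)Cc1ccc(OC)c(OC)c1 | intermediate (not isolated)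
7 | (R)-4-(3,4-dimethoxybenzyl)dihydrofuran-2(3H)-one | COc1ccc(C[C@H]2COC(=O)C2)cc1OC | intermediate
8 | 3,4,5-tris(benzyloxy)benzaldehyde | O=Cc1cc(OCc2ccccc2)c(OCc2ccccc2)c(OCc2ccccc2)c1 | starting material
9 | [3,4,5-tris(benzyloxy)phenyl]methanol | OCc1cc(OCc2ccccc2)c(OCc2ccccc2)c(OCc2ccccc2)c1 | intermediate
10 | 3,4,5-tris(benzyloxy)benzyl bromide | BrCc1cc(OCc2ccccc2)c(OCc2ccccc2)c(OCc2ccccc2)c1 | intermediate
11 | lithium enolate of 7, lithium (R)-3-(3,4-dimethoxybenzyl)-2,3-dihydrofuran-5-olate | COc1ccc(C[C@H]2COC([O-])=C2)cc1OC.[Li+] | intermediate (not isolated)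
12 | (3R,4R)-3-[3,4,5-tris(benzyloxy)benzyl]-4-(3,4-dimethoxybenzyl)dihydrofuran-2(3H)-one | COc1ccc(C[C@H]2COC(=O)[C@@H]2Cc2cc(OCc3ccccc3)c(OCc3ccccc3)c(OCc3ccccc3)c2)cc1OC | intermediate
13 | (3R,4R)-4-(3,4-dimethoxybenzyl)-3-(3,4,5-trihydroxybenzyl)dihydrofuran-2(3H)-one | COc1ccc(C[C@H]2COC(=O)[C@@H]2Cc2cc(O)c(O)c(O)c2)cc1OC | intermediate (key-step precursor)
14 | (3R,4R)-4-(3,4-dimethoxybenzyl)-3-[(5-hydroxy-3,4-dioxocyclohexa-1,5-dien-1-yl)methyl]dihydrofuran-2(3H)-one | COc1ccc(C[C@H]2COC(=O)[C@@H]2CC3=CC(=O)C(=O)C(O)=C3)cc1OC | intermediate (not isolated)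
15 | 3-hydroxy-5-{[(3R,4R)-4-(3,4-dimethoxybenzyl)-2-oxotetrahydrofuran-3-yl]methyl}oxepine-2,7-dione | COc1ccc(C[C@H]2COC(=O)[C@@H]2CC3=CC(=O)OC(=O)C(O)=C3)cc1OC | intermediate (not isolated)
16 | (2E,4Z)-2-hydroxy-4-{[(3R,4R)-4-(3,4-dimethoxybenzyl)-2-oxotetrahydrofuran-3-yl]methyl}hexa-2,4-dienedioic acid | COc1ccc(C[C@H]2COC(=O)[C@@H]2C/C(=C/C(=O)O)/C=C(/O)C(=O)O)cc1OC | intermediate (not isolated)
17 | (2Z)-3-{[(3R,4R)-4-(3,4-dimethoxybenzyl)-2-oxotetrahydrofuran-3-yl]methyl}-5-oxohex-2-enedioic acid | COc1ccc(C[C@H]2COC(=O)[C@@H]2C/C(=C/C(=O)O)CC(=O)C(=O)O)cc1OC | intermediate (not isolated)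
18 | (2Z,4Z)-2-hydroxy-4-{[(3R,4R)-4-(3,4-dimethoxybenzyl)-2-oxotetrahydrofuran-3-yl]methyl}hexa-2,4-dienedioic acid | COc1ccc(C[C@H]2COC(=O)[C@@H]2C/C(=C/C(=O)O)/C=C(\O)C(=O)O)cc1OC | intermediate (not isolated)
19 | 4-{[(3R,4R)-4-(3,4-dimethoxybenzyl)-2-oxotetrahydrofuran-3-yl]methyl}-2-oxo-2H-pyran-6-carboxylic acid | COc1ccc(C[C@H]2COC(=O)[C@@H]2Cc2cc(C(=O)O)oc(=O)c2)cc1OC | target

Total step count: 8
Longest linear sequence: 6 (steps 1, 2, 3, 6, 7, 8); steps 4 and 5 form the short second branch.

Steps most likely to fail

1. Step 8.
- Several processes may compete: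
  - coupling of the quinone with unreacted triol to benzotropolone-type dimers;
  - oxidative decarboxylation of the keto acid by leftover peroxide;
  - slow attack of the peracid on the veratryl ring;
  - incomplete inversion of the enol, which would stall ring closure.
- The fallback sets out from 13 and comes back at 19. It separates cleavage from ring closure and uses no peroxide.
- Lead tetraacetate (2 equiv) in toluene–methanol at 0 °C is the known cleavage of catechols to dimethyl muconates. It should give dimethyl (2E,4Z)-2-hydroxy-4-{[(3R,4R)-4-(3,4-dimethoxybenzyl)-2-oxotetrahydrofuran-3-yl]methyl}hexa-2,4-dienedioate F1, a neutral compound that can be chromatographed.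
- Catalytic TsOH in warm toluene should then invert the enol through its keto form. The ring closes with loss of methanol to methyl 4-{[(3R,4R)-4-(3,4-dimethoxybenzyl)-2-oxotetrahydrofuran-3-yl]methyl}-2-oxo-2H-pyran-6-carboxylate F2.
- Warm aqueous HCl–dioxane, which pyranone-6-carboxylic acids and the butyrolactone tolerate, should free acid 19.

2. Step 2.
- Facial discrimination may be insufficient for the trisubstituted, electron-rich arylidene, or turnover may be slow because of catalyst poisoning.
- The fallback sets out from 3 and comes back at 4. It replaces asymmetric induction by resolution.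
- Hydrogenation over Pd/C in MeOH gives racemic 4-(3,4-dimethoxyphenyl)-3-(methoxycarbonyl)butanoic acid F3.
- Fractional crystallisation with 1-phenylethylamine should give the 1-phenylethylammonium salt of the (R)-acid F4. The enantiomer of the amine is chosen so that this diastereomeric salt is the less soluble one.
- Acidification of the salt releases 4.

3. Step 6.
- Proton transfer between product and enolate may lead to double alkylation. The electron-rich bromide may also decompose before it is consumed.
- The fallback sets out from 7 (with aldehyde 8) and comes back at 13, which also makes steps 4, 5 and 7 unnecessary.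
- Enolate 11 is added to 8 at −78 °C (aldol addition, again anti to the C4 arm). This gives (3S,4R)-3-{hydroxy[3,4,5-tris(benzyloxy)phenyl]methyl}-4-(3,4-dimethoxybenzyl)dihydrofuran-2(3H)-one F5 as both carbinol epimers.
- Hydrogenolysis (H2, Pd/C, EtOH–AcOH) removes the three benzyl ethers and the para-hydroxy-activated benzylic hydroxyl in one operation to give 13.
- Strong acid is avoided in this step so that the benzylic cation does not cyclise onto the veratryl ring.

Further compounds
F1 | step 8 | dimethyl (2E,4Z)-2-hydroxy-4-{[(3R,4R)-4-(3,4-dimethoxybenzyl)-2-oxotetrahydrofuran-3-yl]methyl}hexa-2,4-dienedioate | COc1ccc(C[C@H]2COC(=O)[C@@H]2C/C(=C/C(=O)OC)/C=C(/O)C(=O)OC)cc1OC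
F2 | step 8 | methyl 4-{[(3R,4R)-4-(3,4-dimethoxybenzyl)-2-oxotetrahydrofuran-3-yl]methyl}-2-oxo-2H-pyran-6-carboxylate | COc1ccc(C[C@H]2COC(=O)[C@@H]2Cc2cc(C(=O)OC)oc(=O)c2)cc1OC
F3 | step 2 | racemic 4-(3,4-dimethoxyphenyl)-3-(methoxycarbonyl)butanoic acid | COC(=O)C(CC(=O)O)Cc1ccc(OC)c(OC)c1
F4 | step 2 | 1-phenylethylammonium (R)-4-(3,4-dimethoxyphenyl)-3-(methoxycarbonyl)butanoate, configuration of the single amine enantiomer not encoded in the SMILES | COC(=O)[C@@H](CC(=O)[O-])Cc1ccc(OC)c(OC)c1.CC([NH3+])c1ccccc1
F5 | step 6 | (3S,4R)-3-{hydroxy[3,4,5-tris(benzyloxy)phenyl]methyl}-4-(3,4-dimethoxybenzyl)dihydrofuran-2(3H)-one, both carbinol epimers | COc1ccc(C[C@H]2COC(=O)[C@@H]2C(O)c2cc(OCc3ccccc3)c(OCc3ccccc3)c(OCc3ccccc3)c2)cc1OC
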